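Cedar is charged with more substrate than alder, 3.00 M against 1.00 M, but its excess of reagent over substrate is the same, 1.00 M, so I read the charges below by that difference.

| flask | substrate | reagent | time |
|---|---|---|---|
| alder | 1.00 M | 2.00 M |  |
| larch | 0.500 M | 1.50 M |  |
| birch | 1.00 M | 3.00 M |  |
| ash | 2.00 M | 2.00 M |  |
| cedar | 3.00 M | 4.00 M | 95 s |

| alder run: time / s | alder run: [product] / M | larch run: time / s | larch run: [product] / M | birch run: time / s | birch run: [product] / M | ash run: time / s | ash run: [product] / M |
|---|---|---|---|---|---|---|---|
| 4.2 | 0.055 | 4.2 | 0.009 | 4.2 | 0.074 | 4.2 | 0.099 |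
| 13 | 0.137 | 13 | 0.054 | 13 | 0.207 | 13 | 0.272 |
| 24 | 0.241 | 24 | 0.091 | 24 | 0.336 | 24 | 0.446 |
| 39 | 0.352 | 39 | 0.140 | 39 | 0.472 | 39 | 0.639 |
| 55 | 0.439 | 55 | 0.183 | 55 | 0.582 | 55 | 0.793 |
| 74 | 0.521 | 74 | 0.238 | 74 | 0.670 | 74 | 0.932 |
| 95 | 0.603 | 95 | 0.262 | 95 | 0.751 | 95 | 1.040 |

(standard deviation of a reading: 0.005 M)

- Overall: substrate + reagent -> product.
- Constant volume, constant temperature.
- An order is taken over about fifteen percent of the charge, up and down.

* the power of [substrate] that the first rate follows, about the charge of the alder run; measure it at two percent of substrate made into product (one fixed amount of product, the same in the runs compared)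
* the power of [reagent] that the first rate follows, about the charge of the alder run; measure it at two percent of substrate made into product
* product in the cedar run at 95 s, as a share of the substrate charged

Going down the rows, the excess is 1.00 M in alder, 1.00 M in larch, 2.00 M in birch and 0 M in ash. Setting rows against each other at 13 s, ash over alder reads as a power of 0.989 in substrate, and birch over alder as a power of 1.02 in reagent, so within the scatter I take the rate as k·c_substrate·c_reagent.

The overall equation takes substrate and reagent down by equal amounts, so the excess stays fixed, and for a rate of that form ln(c_reagent/c_substrate) climbs steadily. In alder at 95 s the ratio has gone from 2.00 to 3.52, which gives 168 s, the ratio clock: the time in which that logarithm rises by one at this excess.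

Cedar shares the excess, so I lend it alder's clock. Its ratio starts at 1.33 and reaches 2.35 at 95 s. Substrate is the limiting reagent in cedar, and that ratio puts product at 75.2% of it.

The forecast gives powers of 1 and 1 and a cedar yield of 73.5%, within 70% to 76%, lower than my figure on the grounds of “a slight downward drift in k at high product”.

The flask gives powers of 1.0 and 1.0, and cedar reaches 71.8% at 95 s.

    substrate + reagent ⇌ product + by-product (0.006060 M⁻¹ s⁻¹, 7.870 × 10⁻⁴ M⁻¹ s⁻¹)

The reverse step has a constant 13.0% of the forward one. Cedar's yield means a ratio of 2.18, so its clock reads 193 s, longer than alder's 168 s. Larch has the same excess, and alder's clock puts its half-conversion at 85.9 s, while the larch run reaches it at 85.0 s.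

The numbers in the tables stem from a simulated flask on assumed constants.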